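## Retrosynthetic overview

1. The target is ent-epifisetinidol-(4α→8)-fisetinidol, with a (2S,3S,4S) upper unit and a (2R,3S) lower unit. It is cut last at the interflavan bond C4(upper)–C8(lower): C8 of a (2R,3S)-flavan-3-ol whose C6 is blocked by bromine adds to the C4 benzylic cation (the O-protonated A-ring quinone methide) of a (2S,3S)-flavan-3-ol. Benzyl ethers and both bromines then leave in one hydrogenolysis.
2. Both flavan units have the same constitution, so both go back to one achiral flav-2-ene (4H-chromene) 8. The two enantiomers of IpcBH2 set C2/C3 of either series, and C3 of the upper unit is inverted by oxidation/reduction.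
3. Key disconnection of 8, in ring C: C3–C4 and O1–C8a. This gives the enolate of an aryl methyl ketone (O1–C2–C3, carrying ring B) and a 2-bromobenzyl bromide (C4 and C8a, ring A), joined by C-benzylation and copper-catalysed O-arylation in one flask.
4. Enabling feature: in ring C the ether oxygen O1 sits on aryl carbon C8a next to C4a–C4, and C2 carries ring B, so O1–C2=C3 is an enolate and C4/C8a a 1,3-dielectrophile. Ring A has no C5 substituent and its only oxygen (C7) is para to C4a, which later lets the free C7 phenol open C4 as a quinone methide.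
5. Order of ring formation: rings A and B are bought; ring C of 8 is closed once, in the key step, and serves both halves; the two flavans are joined last.

Key step: step 5

Assumption: IpcBH2 is taken to differentiate the faces of 8 as it does those of 1-arylcycloalkenes; should the sense be the opposite, the reagents of steps 6 and 8 change places and the route is otherwise unchanged.

Assumption: compounds 1 and 6 are taken as commercial.

## Route

Step 1
Reactants: 1 2-bromo-4-hydroxybenzaldehyde
Product: 2 2,5-dibromo-4-hydroxybenzaldehyde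
Conditions: Br2 (1.0 equiv), AcOH, 15 °C
Reagents that add atoms: bromine, BrBr
Why: Electrophilic aromatic bromination in which the hydroxyl group directs ortho and, of its two ortho carbons, C5 is the open one (C3 is squeezed between OH and Br), while the formyl group meta-directs to the same carbon.

Step 2
Reactants: 2 2,5-dibromo-4-hydroxybenzaldehyde
Product: 3 2,5-dibromo-4-(methoxymethoxy)benzaldehyde
Conditions: MOMCl, i-Pr2NEt, CH2Cl2, 0 °C → rt
Reagents that add atoms: chloromethyl methyl ether, COCCl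
Why: O-Alkylation of the phenol (Williamson type) gives an acetal ether that should survive base, hydride, borane and periodinane and can later be removed with mild acid while benzyl ethers stay.

Step 3
Reactants: 3 2,5-dibromo-4-(methoxymethoxy)benzaldehyde
Product: 4 [2,5-dibromo-4-(methoxymethoxy)phenyl]methanol
Conditions: NaBH4, MeOH/THF, 0 °C
Reagents that add atoms: none
Why: Chemoselective NaBH4 reduction of the aldehyde to the benzylic alcohol, with aryl bromides and the acetal inert.

Step 4
Reactants: 4 [2,5-dibromo-4-(methoxymethoxy)phenyl]methanol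
Product: 5 1,4-dibromo-2-(bromomethyl)-5-(methoxymethoxy)benzene
Conditions: CBr4, PPh3, CH2Cl2, 0 °C
Reagents that add atoms: carbon tetrabromide, BrC(Br)(Br)Br
Why: The Appel reaction converts the benzylic alcohol into the bromide under neutral conditions, avoiding the acid that would cleave the methoxymethyl ether.

Step 5
Reactants: 5 1,4-dibromo-2-(bromomethyl)-5-(methoxymethoxy)benzene (1.0 equiv), 6 1-[3,4-bis(benzyloxy)phenyl]ethan-1-one (1.2 equiv)
Product: 8 2-[3,4-bis(benzyloxy)phenyl]-6-bromo-7-(methoxymethoxy)-4H-chromene, via ketone 7 (not isolated)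
Conditions: LiN(SiMe3)2, THF, −78 °C, then 5, −78 → 0 °C; then CuI (10 mol %), 1,10-phenanthroline (20 mol %), Cs2CO3, DMF (THF distilled off), 100 °C, same flask
Reagents that add atoms: none
Why: Proposed new method: the lithium enolate of 6 is C-benzylated by 5 in an SN2 reaction (bond C3–C4), and the enolate of the resulting ketone 7, regenerated by Cs2CO3, is O-arylated at the ortho C–Br bond by monovalent copper through oxidative addition and C–O reductive elimination (bond O1–C8a); the closest known reaction type is the CuI-catalysed domino C-benzylation/O-arylation of 2-bromobenzyl bromides with β-keto esters to 4H-chromenes, together with copper-catalysed intramolecular enolate O-arylation to benzofurans, and the new element is a simple aryl methyl ketone enolate. Ring C closes in a 6-exo mode at the aryl carbon, the breaking C–Br bond lying outside the new ring. No stereocentre is formed, the product being the achiral enol ether that carries the whole C6–C3–C6 skeleton of either flavan unit. The step needs C- over O-alkylation (soft benzylic bromide, lithium enolate in THF), mono- over dialkylation (excess 6, low temperature, enolate fully formed before 5 is added) and O- over C-arylation (C-arylation would require a four-membered ring). Of the two aryl bromides only the one ortho to the new side chain can reach the copper enolate within the molecule, so the C6 bromide should be kept.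

Step 6
Reactants: 8 2-[3,4-bis(benzyloxy)phenyl]-6-bromo-7-(methoxymethoxy)-4H-chromene
Product: 10 (2R,3S)-2-[3,4-bis(benzyloxy)phenyl]-6-bromo-7-(methoxymethoxy)-3,4-dihydro-2H-chromen-3-ol, via dialkylborane 9 (not isolated)
Conditions: IpcBH2 made from (+)-α-pinene, THF, −25 → 0 °C; then NaOH, H2O2, 0 °C → rt
Reagents that add atoms: hydrogen peroxide, OO
Why: Asymmetric hydroboration–oxidation in which boron adds to C3 (β to O1, away from the aryl-bearing C2) and hydrogen to C2 on the same face and the oxidation goes with retention, so that the syn addition fixes the 2,3-trans relation (hydroboration of flav-2-enes is a known route to 2,3-trans-flavan-3-ols) and the reagent fixes the absolute configuration (2R,3S).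

Step 7
Reactants: 10 (2R,3S)-2-[3,4-bis(benzyloxy)phenyl]-6-bromo-7-(methoxymethoxy)-3,4-dihydro-2H-chromen-3-ol
Product: 11 (2R,3S)-2-[3,4-bis(benzyloxy)phenyl]-6-bromo-3,4-dihydro-2H-chromene-3,7-diol
Conditions: HCl (from AcCl), MeOH/THF, 40 °C
Reagents that add atoms: none
Why: Acid-catalysed acetal exchange with methanol removes the methoxymethyl group and frees the C7 phenol that activates C8, while benzyl ethers, aryl bromide and both stereocentres should be untouched.

Step 8
Reactants: 8 2-[3,4-bis(benzyloxy)phenyl]-6-bromo-7-(methoxymethoxy)-4H-chromene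
Product: 13 (2S,3R)-2-[3,4-bis(benzyloxy)phenyl]-6-bromo-7-(methoxymethoxy)-3,4-dihydro-2H-chromen-3-ol, via dialkylborane 12 (not isolated)
Conditions: IpcBH2 made from (−)-α-pinene, THF, −25 → 0 °C; then NaOH, H2O2, 0 °C → rt
Reagents that add atoms: hydrogen peroxide, OO
Why: Mirror image of step 6 (asymmetric hydroboration–oxidation), in which the enantiomeric borane adds to the other face of the same alkene, the syn addition again fixes 2,3-trans, and the reagent gives (2S,3R), which sets C2 of the upper unit.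

Step 9
Reactants: 13 (2S,3R)-2-[3,4-bis(benzyloxy)phenyl]-6-bromo-7-(methoxymethoxy)-3,4-dihydro-2H-chromen-3-ol
Product: 14 (2S)-2-[3,4-bis(benzyloxy)phenyl]-6-bromo-7-(methoxymethoxy)-2H-chromen-3(4H)-one
Conditions: Dess–Martin periodinane, NaHCO3, CH2Cl2, rt
Reagents that add atoms: none
Why: Dess–Martin oxidation of the secondary alcohol to the flavan-3-one under buffered, non-enolising conditions should keep the C2 configuration and clears C3 for inversion.

Step 10
Reactants: 14 (2S)-2-[3,4-bis(benzyloxy)phenyl]-6-bromo-7-(methoxymethoxy)-2H-chromen-3(4H)-one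
Product: 15 (2S,3S)-2-[3,4-bis(benzyloxy)phenyl]-6-bromo-7-(methoxymethoxy)-3,4-dihydro-2H-chromen-3-ol
Conditions: LiBH(s-Bu)3, THF, −78 °C; H2O quench
Reagents that add atoms: none
Why: Reduction with the bulky hydride LiBH(s-Bu)3 should occur from the face opposite the C2 aryl group and give the 2,3-cis alcohol (the standard catechin-to-epicatechin inversion), so that C3 is set by substrate control from C2.

Step 11
Reactants: 15 (2S,3S)-2-[3,4-bis(benzyloxy)phenyl]-6-bromo-7-(methoxymethoxy)-3,4-dihydro-2H-chromen-3-ol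
Product: 16 (2S,3S)-2-[3,4-bis(benzyloxy)phenyl]-6-bromo-3,4-dihydro-2H-chromene-3,7-diol
Conditions: HCl (from AcCl), MeOH/THF, 40 °C
Reagents that add atoms: none
Why: Acid-catalysed acetal exchange as in step 7 frees the C7 phenol, which is needed to activate the para-benzylic C4 in the next step.

Step 12
Reactants: 16 (2S,3S)-2-[3,4-bis(benzyloxy)phenyl]-6-bromo-3,4-dihydro-2H-chromene-3,7-diol
Product: 18 (2S,3S,4R)-2-[3,4-bis(benzyloxy)phenyl]-6-bromo-4-methoxy-3,4-dihydro-2H-chromene-3,7-diol, via quinone methide 17 (not isolated)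
Conditions: DDQ (1.05 equiv), MeOH/CH2Cl2 (1:1), −20 → 0 °C
Reagents that add atoms: methanol, CO
Why: Quinone dehydrogenation of a para-alkyl phenol, in which DDQ takes hydride from C4 (para to the free C7 hydroxyl) to give the A-ring quinone methide 17 and methanol adds 1,6 to C4 anti to the C3 hydroxyl with re-aromatisation; the C4 centre formed here is provisional and is erased in step 13.

Step 13
Reactants: 18 (2S,3S,4R)-2-[3,4-bis(benzyloxy)phenyl]-6-bromo-4-methoxy-3,4-dihydro-2H-chromene-3,7-diol, 11 (2R,3S)-2-[3,4-bis(benzyloxy)phenyl]-6-bromo-3,4-dihydro-2H-chromene-3,7-diol (3 equiv, excess recovered)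
Product: 20 (2S,3S,4S)-2-[3,4-bis(benzyloxy)phenyl]-4-{(2R,3S)-2-[3,4-bis(benzyloxy)phenyl]-6-bromo-3,7-dihydroxy-3,4-dihydro-2H-chromen-8-yl}-6-bromo-3,4-dihydro-2H-chromene-3,7-diol, via benzylic cation 19 (not isolated)
Conditions: BF3·OEt2 (0.5 equiv), CH2Cl2/THF (4:1), −20 → 0 °C, slow addition of 18 to 11
Reagents that add atoms: none
Why: BF3 binds the C4 methoxy oxygen and ionises the C4–O bond to the para-hydroxybenzylic cation 19 (stabilised by the free C7 hydroxyl; under these Lewis-acidic conditions the electrophile is this cation and not a neutral quinone methide), and C8 of 11 (the only free carbon ortho or para to its ring oxygens, since C6 carries bromine) attacks C4 in a Friedel–Crafts alkylation that copies the biosynthetic chain extension, entering anti to the axial C3 hydroxyl and the C2 aryl group to give the 3,4-trans (4S) configuration, while excess 11 and slow addition of 18 hold back self-condensation of 18 through its own C8.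

Step 14
Reactants: 20 (2S,3S,4S)-2-[3,4-bis(benzyloxy)phenyl]-4-{(2R,3S)-2-[3,4-bis(benzyloxy)phenyl]-6-bromo-3,7-dihydroxy-3,4-dihydro-2H-chromen-8-yl}-6-bromo-3,4-dihydro-2H-chromene-3,7-diol
Product: 21 (2S,3S,4S)-2-(3,4-dihydroxyphenyl)-4-[(2R,3S)-2-(3,4-dihydroxyphenyl)-3,7-dihydroxy-3,4-dihydro-2H-chromen-8-yl]-3,4-dihydro-2H-chromene-3,7-diol
Conditions: H2 (1 atm), Pd(OH)2/C, Et3N (2.2 equiv), THF/MeOH, rt
Reagents that add atoms: none
Why: Hydrogenolysis over Pd(OH)2/C should cleave the four benzyl ethers and, with Et3N as HBr scavenger, both aryl C–Br bonds, while the C–C interflavan bond and all five stereocentres are not affected.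

## Compound list

1 | 2-bromo-4-hydroxybenzaldehyde | O=Cc1ccc(O)cc1Br | starting material
2 | 2,5-dibromo-4-hydroxybenzaldehyde | O=Cc1cc(Br)c(O)cc1Br | intermediate
3 | 2,5-dibromo-4-(methoxymethoxy)benzaldehyde | COCOc1cc(Br)c(C=O)cc1Br | intermediate
4 | [2,5-dibromo-4-(methoxymethoxy)phenyl]methanol | COCOc1cc(Br)c(CO)cc1Br | intermediate
5 | 1,4-dibromo-2-(bromomethyl)-5-(methoxymethoxy)benzene | COCOc1cc(Br)c(CBr)cc1Br | intermediate
6 | 1-[3,4-bis(benzyloxy)phenyl]ethan-1-one | CC(=O)c1ccc(OCc2ccccc2)c(OCc2ccccc2)c1 | starting material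
7 | 1-[3,4-bis(benzyloxy)phenyl]-3-[2,5-dibromo-4-(methoxymethoxy)phenyl]propan-1-one | COCOc1cc(Br)c(CCC(=O)c2ccc(OCc3ccccc3)c(OCc3ccccc3)c2)cc1Br | intermediate (not isolated)
8 | 2-[3,4-bis(benzyloxy)phenyl]-6-bromo-7-(methoxymethoxy)-4H-chromene | COCOc1cc2OC(=CCc2cc1Br)c1ccc(OCc2ccccc2)c(OCc2ccccc2)c1 | intermediate
9 | isopinocampheyl(flavan-3-yl)borane with the C2/C3 configuration of 10, boron at C3 in place of OH, isopinocampheyl group from (+)-α-pinene | COCOc1cc2O[C@@H]([C@@H](B[C@@H]3C[C@@H]4C[C@H]([C@H]3C)C4(C)C)Cc2cc1Br)c1ccc(OCc2ccccc2)c(OCc2ccccc2)c1 | intermediate (not isolated)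
10 | (2R,3S)-2-[3,4-bis(benzyloxy)phenyl]-6-bromo-7-(methoxymethoxy)-3,4-dihydro-2H-chromen-3-ol | COCOc1cc2O[C@@H]([C@@H](O)Cc2cc1Br)c1ccc(OCc2ccccc2)c(OCc2ccccc2)c1 | intermediate
11 | (2R,3S)-2-[3,4-bis(benzyloxy)phenyl]-6-bromo-3,4-dihydro-2H-chromene-3,7-diol | Oc1cc2O[C@@H]([C@@H](O)Cc2cc1Br)c1ccc(OCc2ccccc2)c(OCc2ccccc2)c1 | intermediate
12 | isopinocampheyl(flavan-3-yl)borane with the C2/C3 configuration of 13, boron at C3 in place of OH, isopinocampheyl group from (−)-α-pinene | COCOc1cc2O[C@H]([C@H](B[C@H]3C[C@H]4C[C@@H]([C@@H]3C)C4(C)C)Cc2cc1Br)c1ccc(OCc2ccccc2)c(OCc2ccccc2)c1 | intermediate (not isolated)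
13 | (2S,3R)-2-[3,4-bis(benzyloxy)phenyl]-6-bromo-7-(methoxymethoxy)-3,4-dihydro-2H-chromen-3-ol | COCOc1cc2O[C@H]([C@H](O)Cc2cc1Br)c1ccc(OCc2ccccc2)c(OCc2ccccc2)c1 | intermediate
14 | (2S)-2-[3,4-bis(benzyloxy)phenyl]-6-bromo-7-(methoxymethoxy)-2H-chromen-3(4H)-one | COCOc1cc2O[C@H](C(=O)Cc2cc1Br)c1ccc(OCc2ccccc2)c(OCc2ccccc2)c1 | intermediate
15 | (2S,3S)-2-[3,4-bis(benzyloxy)phenyl]-6-bromo-7-(methoxymethoxy)-3,4-dihydro-2H-chromen-3-ol | COCOc1cc2O[C@H]([C@@H](O)Cc2cc1Br)c1ccc(OCc2ccccc2)c(OCc2ccccc2)c1 | intermediate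
16 | (2S,3S)-2-[3,4-bis(benzyloxy)phenyl]-6-bromo-3,4-dihydro-2H-chromene-3,7-diol | Oc1cc2O[C@H]([C@@H](O)Cc2cc1Br)c1ccc(OCc2ccccc2)c(OCc2ccccc2)c1 | intermediate
17 | (2S,3S)-2-[3,4-bis(benzyloxy)phenyl]-6-bromo-3-hydroxy-2,3-dihydro-7H-chromen-7-one (A-ring quinone methide) | O=C1C=C2O[C@H]([C@@H](O)C=C2C=C1Br)c1ccc(OCc2ccccc2)c(OCc2ccccc2)c1 | intermediate (not isolated)
18 | (2S,3S,4R)-2-[3,4-bis(benzyloxy)phenyl]-6-bromo-4-methoxy-3,4-dihydro-2H-chromene-3,7-diol | Oc1cc2O[C@H]([C@@H](O)[C@H](OC)c2cc1Br)c1ccc(OCc2ccccc2)c(OCc2ccccc2)c1 | intermediate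
19 | (2S,3S)-2-[3,4-bis(benzyloxy)phenyl]-6-bromo-3,7-dihydroxy-3,4-dihydro-2H-chromen-4-ylium methoxytrifluoroborate (C4 benzylic cation, ion pair) | Oc1cc2O[C@H]([C@@H](O)[CH+]c2cc1Br)c1ccc(OCc2ccccc2)c(OCc2ccccc2)c1.CO[B-](F)(F)F | intermediate (not isolated)
20 | (2S,3S,4S)-2-[3,4-bis(benzyloxy)phenyl]-4-{(2R,3S)-2-[3,4-bis(benzyloxy)phenyl]-6-bromo-3,7-dihydroxy-3,4-dihydro-2H-chromen-8-yl}-6-bromo-3,4-dihydro-2H-chromene-3,7-diol | Oc1c(Br)cc2c(c1)O[C@@H](c1ccc(OCc3ccccc3)c(OCc3ccccc3)c1)[C@@H](O)[C@@H]2c1c(O)c(Br)cc2c1O[C@H](c1ccc(OCc3ccccc3)c(OCc3ccccc3)c1)[C@@H](O)C2 | intermediate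
21 | (2S,3S,4S)-2-(3,4-dihydroxyphenyl)-4-[(2R,3S)-2-(3,4-dihydroxyphenyl)-3,7-dihydroxy-3,4-dihydro-2H-chromen-8-yl]-3,4-dihydro-2H-chromene-3,7-diol | Oc1ccc2c(c1)O[C@@H](c1ccc(O)c(O)c1)[C@@H](O)[C@@H]2c1c(O)ccc2c1O[C@H](c1ccc(O)c(O)c1)[C@@H](O)C2 | target

## Step count and risks

Total step count: 14. Longest linear sequence: 12 steps (steps 1–5 and 8–14).

Steps most likely to fail:

**Step 5** (Proposed new method). The copper-catalysed C–O closure of a non-stabilised ketone enolate may be too slow, so that a second benzylation, aldol self-condensation or intermolecular coupling at the aryl bromides takes over. The fallback uses known chemistry and closes ring C through O1–C2 instead. It sets out from 6 and comes back to the route at 8. Purchased 5-bromo-2,4-dihydroxybenzaldehyde F1 is protected selectively at the non-chelated 4-hydroxyl (MOMCl, K2CO3, acetone) to give 5-bromo-2-hydroxy-4-(methoxymethoxy)benzaldehyde F2. Claisen–Schmidt condensation of F2 with 6 (KOH, EtOH) should give (E)-1-[3,4-bis(benzyloxy)phenyl]-3-[5-bromo-2-hydroxy-4-(methoxymethoxy)phenyl]prop-2-en-1-one F3. Hydrogenation of the C=C bond alone (H2, RhCl(PPh3)3, benzene/EtOH) should give 1-[3,4-bis(benzyloxy)phenyl]-3-[5-bromo-2-hydroxy-4-(methoxymethoxy)phenyl]propan-1-one F4, which equilibrates with its cyclic hemiketal. Cyclodehydration (PPTS cat., benzene, 4 Å molecular sieves, 60 °C) should then give flav-2-ene 8.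

**Step 12.** The product phenol may be over-oxidised by a second hydride loss, or the quinone methide may tautomerise to the flav-3-en-3-ol before methanol adds. The fallback brings in the C4 oxygen without phenol oxidation, through a flav-3-ene. It sets out from 13 and comes back at 18. Mesylation of 13 (MsCl, Et3N) gives (2S,3R)-2-[3,4-bis(benzyloxy)phenyl]-6-bromo-7-(methoxymethoxy)-3,4-dihydro-2H-chromen-3-yl methanesulfonate F5. E2 elimination with DBU can only go toward C4, because the C2 hydrogen is cis to the leaving group, and should give (2R)-2-[3,4-bis(benzyloxy)phenyl]-6-bromo-7-(methoxymethoxy)-2H-chromene F6. Dimethyldioxirane in acetone/MeOH at −20 °C should epoxidise anti to the C2 aryl group, and methanol should open the epoxide at benzylic C4, giving (2S,3R,4S)-2-[3,4-bis(benzyloxy)phenyl]-6-bromo-4-methoxy-7-(methoxymethoxy)-3,4-dihydro-2H-chromen-3-ol F7. Dess–Martin oxidation then gives (2S,4S)-2-[3,4-bis(benzyloxy)phenyl]-6-bromo-4-methoxy-7-(methoxymethoxy)-2H-chromen-3(4H)-one F8. LiBH(s-Bu)3 should attack anti to the C2 aryl and C4 methoxy groups, which lie on the same face, giving (2S,3S,4S)-2-[3,4-bis(benzyloxy)phenyl]-6-bromo-4-methoxy-7-(methoxymethoxy)-3,4-dihydro-2H-chromen-3-ol F9. Finally HCl in MeOH removes the methoxymethyl group and equilibrates the C4 methoxy group through the benzylic cation to the 3,4-trans compound 18.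

**Step 6** (and its mirror image, step 8). The facial selectivity of the borane may be insufficient or reversed, or the β-aryloxy borane may undergo β-elimination with ring opening. The fallback replaces reagent control by resolution. It sets out from 8 and comes back at 10 and 13. Hydroboration with BH3·SMe2 (THF, 0 °C; then NaOH, H2O2), known for flav-2-enes, should give the racemic 2,3-trans alcohol F10. Its enantiomers are separated by preparative chromatography on a chiral stationary phase. Both are needed in equal amounts, 10 for the lower and 13 for the upper unit.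

## Further compounds

F1 | step 5 | 5-bromo-2,4-dihydroxybenzaldehyde (purchased) | Oc1cc(O)c(C=O)cc1Br
F2 | step 5 | 5-bromo-2-hydroxy-4-(methoxymethoxy)benzaldehyde | COCOc1cc(O)c(C=O)cc1Br
F3 | step 5 | (E)-1-[3,4-bis(benzyloxy)phenyl]-3-[5-bromo-2-hydroxy-4-(methoxymethoxy)phenyl]prop-2-en-1-one | COCOc1cc(O)c(/C=C/C(=O)c2ccc(OCc3ccccc3)c(OCc3ccccc3)c2)cc1Br
F4 | step 5 | 1-[3,4-bis(benzyloxy)phenyl]-3-[5-bromo-2-hydroxy-4-(methoxymethoxy)phenyl]propan-1-one | COCOc1cc(O)c(CCC(=O)c2ccc(OCc3ccccc3)c(OCc3ccccc3)c2)cc1Br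
F5 | step 12 | (2S,3R)-2-[3,4-bis(benzyloxy)phenyl]-6-bromo-7-(methoxymethoxy)-3,4-dihydro-2H-chromen-3-yl methanesulfonate | COCOc1cc2O[C@H]([C@H](OS(C)(=O)=O)Cc2cc1Br)c1ccc(OCc2ccccc2)c(OCc2ccccc2)c1
F6 | step 12 | (2R)-2-[3,4-bis(benzyloxy)phenyl]-6-bromo-7-(methoxymethoxy)-2H-chromene | COCOc1cc2O[C@H](C=Cc2cc1Br)c1ccc(OCc2ccccc2)c(OCc2ccccc2)c1
F7 | step 12 | (2S,3R,4S)-2-[3,4-bis(benzyloxy)phenyl]-6-bromo-4-methoxy-7-(methoxymethoxy)-3,4-dihydro-2H-chromen-3-ol | COCOc1cc2O[C@H]([C@H](O)[C@@H](OC)c2cc1Br)c1ccc(OCc2ccccc2)c(OCc2ccccc2)c1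
F8 | step 12 | (2S,4S)-2-[3,4-bis(benzyloxy)phenyl]-6-bromo-4-methoxy-7-(methoxymethoxy)-2H-chromen-3(4H)-one | COCOc1cc2O[C@H](C(=O)[C@@H](OC)c2cc1Br)c1ccc(OCc2ccccc2)c(OCc2ccccc2)c1
F9 | step 12 | (2S,3S,4S)-2-[3,4-bis(benzyloxy)phenyl]-6-bromo-4-methoxy-7-(methoxymethoxy)-3,4-dihydro-2H-chromen-3-ol | COCOc1cc2O[C@H]([C@@H](O)[C@@H](OC)c2cc1Br)c1ccc(OCc2ccccc2)c(OCc2ccccc2)c1
F10 | step 6 | racemic 2,3-trans-2-[3,4-bis(benzyloxy)phenyl]-6-bromo-7-(methoxymethoxy)-3,4-dihydro-2H-chromen-3-ol (equimolar 10 and 13) | COCOc1cc2O[C@@H]([C@@H](O)Cc2cc1Br)c1ccc(OCc2ccccc2)c(OCc2ccccc2)c1.COCOc1cc2O[C@H]([C@H](O)Cc2cc1Br)c1ccc(OCc2ccccc2)c(OCc2ccccc2)c1
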